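## Retrosynthetic overview

1. The rings are joined late at the depside ester O5'–C(=O). The partners are the ring A acid (3-formyl-2-hydroxy-4-methoxy-6-methylbenzoic acid, from orsellinic acid) and a ring B phenol held as its tert-butyl ester. CF3CO2H then frees the C1' acid.
2. Feature used: in ring B the oxygens at C2' and C4' flank C3' (CHO), a third oxygen sits at C5' beside the C6' methyl, and C1' carries the carboxyl group. This is the pattern of a 5-alkoxy-6-methyl-2,4-dioxocyclohexane-1-carboxylate, in which C3' is a nucleophilic dione methylene.
3. Ring B is therefore built at the dihydro level by Michael–Claisen annulation of tert-butyl acetoacetate with ethyl (Z)-2-(benzyloxy)but-2-enoate (bonds C1'–C6' and C3'–C4'). The C5' oxygen arrives with the acceptor.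
4. The formyl carbon is placed on C3' while it is still a dione carbon. The ring is then dehydrogenated across C1'–C6' by selenoxide elimination, and hydrogenolysis bares the 5'-OH.
5. Ring order: ring A is bought as an arene. Ring B is closed in step 3, aromatised in step 6 and joined to ring A in step 12.

Key step: step 3

Assumption: the target is achiral. Compounds 8 to 11 are racemic and their SMILES show relative configuration only. Compound 8 is drawn as one enol tautomer of the 2,4-dione. Primed locants count ring B from the carboxyl-bearing carbon C1', and unprimed locants refer to ring A.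

## Route

Step 1
Reactants: 1 ethyl 2-(benzyloxy)acetate; 2 acetaldehyde
Product: 3 ethyl 2-(benzyloxy)-3-hydroxybutanoate (racemic syn/anti mixture)
Conditions: LDA (1.1 equiv), THF, −78 °C; then 2, −78 °C; AcOH quench
Reagents that add atoms: none
Why: Directed aldol addition of the chelated lithium enolate of the glycolate ester to acetaldehyde at low temperature, where the enolate neither rearranges nor self-condenses; the two new stereocentres need no control because both are removed in step 2.

Step 2
Reactants: 3 ethyl 2-(benzyloxy)-3-hydroxybutanoate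
Product: 5 ethyl (Z)-2-(benzyloxy)but-2-enoate, via mesylate 4 (not isolated)
Conditions: MsCl, Et3N, CH2Cl2, 0 °C; then DBU, 0 °C → rt
Reagents that add atoms: none
Why: Mesylation followed by DBU-induced E1cB elimination through the ester enolate lets both diastereomers of 4 converge on the more stable (Z)-enol ether with the methyl group trans to the ester; the alkene geometry has no bearing on step 3.

Step 3
Reactants: 5 ethyl (Z)-2-(benzyloxy)but-2-enoate; 6 tert-butyl acetoacetate
Product: 8 tert-butyl trans-5-(benzyloxy)-2-hydroxy-6-methyl-4-oxocyclohex-1-ene-1-carboxylate (racemic; enol form of the 2,4-dione), via open-chain Michael adduct 7 (not isolated)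
Conditions: 6, KOC(CH3)3 (1.0 equiv), (CH3)3COH, rt; then 5, concentrated solution, reflux; cold 1 M HCl to pH 3
Reagents that add atoms: none
Why: KOC(CH3)3 turns 6 into its potassium enolate, whose central carbon (future C1') adds to the β-carbon of 5 (future C6'); proton transfer within adduct 7 then supplies a small equilibrium amount of the terminal methyl-ketone enolate (future C3'), which acylates on the ethyl ester carbon (future C4') with loss of ethoxide. The closest known reaction type is the Michael–Claisen annulation of acetoacetates with crotonates to dihydroresorcylates; the α-benzyloxy group makes this acceptor less electrophilic than a plain crotonate, so all steps before the last are reversible and the sequence is pulled through by irreversible deprotonation of the acidic 2,4-dione. The one ring closure is 6-(enolendo)-exo-trig, because both carbons of the enolate C2'=C3' end up inside the new ring, a mode that is favoured for six-membered rings. C6' is created in the conjugate addition and C5' on protonation, and since the addition is reversible and C5' (α to the C4' ketone) epimerises in base, the trans diequatorial C5'-OBn/C6'-CH3 arrangement should result under thermodynamic control; both centres are erased in step 6, so the outcome is not critical. The selectivity needed is one of connectivity only: four-membered alternatives are excluded by strain, the tert-butyl ester is too hindered to accept an acyl transfer or to transesterify, the poorly nucleophilic tert-butoxide suppresses retro-Claisen deacetylation of 7, and pre-forming the enolate without excess base limits γ-deprotonation of 5.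

Step 4
Reactants: 8 tert-butyl trans-5-(benzyloxy)-2-hydroxy-6-methyl-4-oxocyclohex-1-ene-1-carboxylate
Product: 9 tert-butyl 5-(benzyloxy)-3-[(dimethylamino)methylidene]-6-methyl-2,4-dioxocyclohexane-1-carboxylate (racemic; CO2tBu at C1' trans to CH3 at C6'; OBn at C5' trans to CH3)
Conditions: Me2NCH(OMe)2 (1.1 equiv), CH2Cl2, rt
Reagents that add atoms: N,N-dimethylformamide dimethyl acetal, COC(OC)N(C)C
Why: Condensation of an amide acetal with the acidic methylene of a cyclic 1,3-dione, the standard route to 2-(aminomethylene)-1,3-diones, puts the future formyl carbon on C3' at the aldehyde oxidation level under neutral conditions that spare the tert-butyl β-keto ester, blocks C3' against selenium in step 5 and leaves C1'–H as the only acidic C–H; C1' equilibrates to the all-equatorial isomer.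

Step 5
Reactants: 9 tert-butyl 5-(benzyloxy)-3-[(dimethylamino)methylidene]-6-methyl-2,4-dioxocyclohexane-1-carboxylate
Product: 10 tert-butyl 5-(benzyloxy)-3-[(dimethylamino)methylidene]-6-methyl-2,4-dioxo-1-(phenylselanyl)cyclohexane-1-carboxylate (racemic; SePh trans to CH3 at C6' and so cis to C6'–H)
Conditions: LiN(SiMe3)2 (1.1 equiv), THF, −78 °C; PhSeCl, −78 °C
Reagents that add atoms: benzeneselenenyl chloride, Cl[Se]c1ccccc1
Why: α-Selenenylation of a β-keto ester enolate, in which PhSeCl should approach the C1' enolate carbon from the face opposite the neighbouring C6' methyl group and so set the new quaternary centre with selenium cis to C6'–H, as the following syn-elimination demands.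

Step 6
Reactants: 10 tert-butyl 5-(benzyloxy)-3-[(dimethylamino)methylidene]-6-methyl-2,4-dioxo-1-(phenylselanyl)cyclohexane-1-carboxylate
Product: 13 tert-butyl 5-(benzyloxy)-3-formyl-2,4-dihydroxy-6-methylbenzoate, via selenoxide 11 (not isolated), via quinoid enaminone 12 (not isolated)
Conditions: mCPBA (1.0 equiv), CH2Cl2, −78 °C → rt; then THF–10% aq. citric acid, rt
Reagents that add atoms: water, O
Why: Selenoxide syn-elimination introduces the C1'=C6' double bond below room temperature, the resulting dienone enolises at C5' to 12 (the neutral form of the aromatic dimethyliminium phenolate, the kind of species a Vilsmeier formylation delivers) and mild aqueous acid hydrolyses it to the aldehyde, so the ring is dehydrogenated without free oxidant, strong acid or heat that could oxidise the arene, cleave the tert-butyl ester or expel benzyl alcohol; all three stereocentres disappear.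

Step 7
Reactants: 13 tert-butyl 5-(benzyloxy)-3-formyl-2,4-dihydroxy-6-methylbenzoate
Product: 14 tert-butyl 3-formyl-2,4,5-trihydroxy-6-methylbenzoate
Conditions: H2 (1 atm), Pd/C, EtOAc, rt, stopped after one equivalent of H2; product kept under Ar and used at once
Reagents that add atoms: none
Why: Catalytic hydrogenolysis of an aryl benzyl ether is much faster than reduction of an aryl aldehyde held between two hydrogen-bonding hydroxyls, and it leaves the tert-butyl ester untouched.

Step 8
Reactants: 15 orsellinic acid
Product: 16 benzyl 2,4-dihydroxy-6-methylbenzoate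
Conditions: BnBr, KHCO3, DMF, rt
Reagents that add atoms: benzyl bromide, BrCc1ccccc1
Why: SN2 alkylation of the carboxylate, the only group that KHCO3 deprotonates, so both phenols stay free and the acid is secured against decarboxylation.

Step 9
Reactants: 16 benzyl 2,4-dihydroxy-6-methylbenzoate
Product: 17 benzyl 2-hydroxy-4-methoxy-6-methylbenzoate
Conditions: MeI (1.0 equiv), K2CO3 (1.0 equiv), acetone, reflux
Reagents that add atoms: iodomethane, CI
Why: Williamson etherification that tells the two phenols apart, since the 2-OH is hydrogen-bonded to the neighbouring ester carbonyl while the 4-OH is more acidic and unhindered.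

Step 10
Reactants: 17 benzyl 2-hydroxy-4-methoxy-6-methylbenzoate
Product: 18 benzyl 3-formyl-2-hydroxy-4-methoxy-6-methylbenzoate
Conditions: MgCl2 (anhydrous), Et3N, (CH2O)n, MeCN, reflux; 1 M HCl work-up
Reagents that add atoms: paraformaldehyde (reacts as formaldehyde), C=O
Why: Magnesium-mediated ortho-formylation of phenols (Casnati–Skattebøl reaction) delivers formaldehyde within the magnesium phenoxide only to a position ortho to the phenol oxygen, and as C3 is the sole free ortho position the C5 regioisomer cannot arise; a second formaldehyde accepts hydride from the hydroxymethyl stage.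

Step 11
Reactants: 18 benzyl 3-formyl-2-hydroxy-4-methoxy-6-methylbenzoate
Product: 19 3-formyl-2-hydroxy-4-methoxy-6-methylbenzoic acid
Conditions: H2 (1 atm), Pd/C, EtOAc, rt
Reagents that add atoms: none
Why: Hydrogenolysis of the benzyl ester frees the di-ortho-substituted acid under neutral conditions, where saponification would need forcing base, and the chelated aldehyde is retained.

Step 12
Reactants: 14 tert-butyl 3-formyl-2,4,5-trihydroxy-6-methylbenzoate; 19 3-formyl-2-hydroxy-4-methoxy-6-methylbenzoic acid
Product: 20 tert-butyl 3-formyl-5-[(3-formyl-2-hydroxy-4-methoxy-6-methylbenzoyl)oxy]-2,4-dihydroxy-6-methylbenzoate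
Conditions: DCC, DMAP (cat.), CH2Cl2, 0 °C → rt, Ar
Reagents that add atoms: none
Why: Steglich esterification, in which the carbodiimide-activated acid is taken up by the 5'-OH, the only hydroxyl not locked in a six-membered hydrogen-bond chelate (2-OH of 19 to CHO and CO2H; 2'-OH of 14 to the ester; 4'-OH of 14 to CHO), and any ester formed first at O4' can move to O5' by a 1,2-acyl shift across the catechol because this restores the 4'-OH to CHO chelate.

Step 13
Reactants: 20 tert-butyl 3-formyl-5-[(3-formyl-2-hydroxy-4-methoxy-6-methylbenzoyl)oxy]-2,4-dihydroxy-6-methylbenzoate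
Product: 21 target
Conditions: CF3CO2H–CH2Cl2, 0 °C → rt
Reagents that add atoms: none
Why: Acidolysis of the tert-butyl ester through the tert-butyl cation, which leaves as isobutene; the aryl ester link, the two chelated aldehydes and the methyl ether do not react with anhydrous CF3CO2H at or below room temperature, and the low temperature guards the resorcylic acid against decarboxylation.

## Compound list

1 | ethyl 2-(benzyloxy)acetate | CCOC(=O)COCc1ccccc1 | starting material
2 | acetaldehyde | CC=O | starting material
3 | ethyl 2-(benzyloxy)-3-hydroxybutanoate (racemic syn/anti mixture) | CCOC(=O)C(OCc1ccccc1)C(C)O | intermediate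
4 | ethyl 2-(benzyloxy)-3-[(methylsulfonyl)oxy]butanoate (diastereomer mixture, not isolated) | CCOC(=O)C(OCc1ccccc1)C(C)OS(C)(=O)=O | intermediate
5 | ethyl (Z)-2-(benzyloxy)but-2-enoate | C/C=C(\OCc1ccccc1)C(=O)OCC | intermediate
6 | tert-butyl acetoacetate | CC(=O)CC(=O)OC(C)(C)C | starting material
7 | 1-tert-butyl 5-ethyl 2-acetyl-4-(benzyloxy)-3-methylpentanedioate (diastereomer mixture, present as potassium enolate, not isolated) | CCOC(=O)C(OCc1ccccc1)C(C)C(C(C)=O)C(=O)OC(C)(C)C | intermediate
8 | tert-butyl trans-5-(benzyloxy)-2-hydroxy-6-methyl-4-oxocyclohex-1-ene-1-carboxylate (racemic; enol form of the 2,4-dione) | CC(C)(C)OC(=O)C1=C(O)CC(=O)[C@@H](OCc2ccccc2)[C@@H]1C | intermediate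
9 | tert-butyl 5-(benzyloxy)-3-[(dimethylamino)methylidene]-6-methyl-2,4-dioxocyclohexane-1-carboxylate (racemic; 1,6-trans and 5,6-trans; push–pull C=C geometry not fixed) | CC(C)(C)OC(=O)[C@H]1C(=O)C(=CN(C)C)C(=O)[C@@H](OCc2ccccc2)[C@@H]1C | intermediate
10 | tert-butyl 5-(benzyloxy)-3-[(dimethylamino)methylidene]-6-methyl-2,4-dioxo-1-(phenylselanyl)cyclohexane-1-carboxylate (racemic; SePh cis to C6'–H; OBn trans to CH3) | CC(C)(C)OC(=O)[C@]1([Se]c2ccccc2)C(=O)C(=CN(C)C)C(=O)[C@@H](OCc2ccccc2)[C@@H]1C | intermediate
11 | selenoxide of 10 (mixture at selenium, not isolated) | CC(C)(C)OC(=O)[C@]1([Se](=O)c2ccccc2)C(=O)C(=CN(C)C)C(=O)[C@@H](OCc2ccccc2)[C@@H]1C | intermediate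
12 | tert-butyl 3-(benzyloxy)-5-[(dimethylamino)methylidene]-4-hydroxy-2-methyl-6-oxocyclohexa-1,3-diene-1-carboxylate (quinoid form of the aromatic dimethyliminium phenolate, not isolated) | CC(C)(C)OC(=O)C1=C(C)C(OCc2ccccc2)=C(O)C(=CN(C)C)C1=O | intermediate
13 | tert-butyl 5-(benzyloxy)-3-formyl-2,4-dihydroxy-6-methylbenzoate | CC(C)(C)OC(=O)c1c(C)c(OCc2ccccc2)c(O)c(C=O)c1O | intermediate
14 | tert-butyl 3-formyl-2,4,5-trihydroxy-6-methylbenzoate | CC(C)(C)OC(=O)c1c(C)c(O)c(O)c(C=O)c1O | intermediate
15 | orsellinic acid (2,4-dihydroxy-6-methylbenzoic acid) | Cc1cc(O)cc(O)c1C(=O)O | starting material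
16 | benzyl 2,4-dihydroxy-6-methylbenzoate | Cc1cc(O)cc(O)c1C(=O)OCc2ccccc2 | intermediate
17 | benzyl 2-hydroxy-4-methoxy-6-methylbenzoate | COc1cc(C)c(C(=O)OCc2ccccc2)c(O)c1 | intermediate
18 | benzyl 3-formyl-2-hydroxy-4-methoxy-6-methylbenzoate | COc1cc(C)c(C(=O)OCc2ccccc2)c(O)c1C=O | intermediate
19 | 3-formyl-2-hydroxy-4-methoxy-6-methylbenzoic acid | COc1cc(C)c(C(=O)O)c(O)c1C=O | intermediate
20 | tert-butyl 3-formyl-5-[(3-formyl-2-hydroxy-4-methoxy-6-methylbenzoyl)oxy]-2,4-dihydroxy-6-methylbenzoate | COc1cc(C)c(C(=O)Oc2c(C)c(C(=O)OC(C)(C)C)c(O)c(C=O)c2O)c(O)c1C=O | intermediate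
21 | target | COc1cc(C)c(C(=O)Oc2c(C)c(C(=O)O)c(O)c(C=O)c2O)c(O)c1C=O | target

## Step count and risks

Total step count: 13.
Longest linear sequence: 9 steps (steps 1 to 7, then 12 and 13).

**Risk 1, step 3.** The conjugate addition may be slow. The α-benzyloxy group feeds electron density to the β-carbon and the β-methyl group hinders it. Base-induced γ-deprotonation and deconjugation of the acceptor, or retro-Michael cleavage, could then outrun ring closure.

The fallback exchanges the roles of donor and acceptor. It sets out from 1, 2 and 6. A Knoevenagel condensation of 6 with 2 (piperidine, AcOH, CH2Cl2, 0 °C) gives tert-butyl 2-ethylidene-3-oxobutanoate F1, a doubly activated acceptor. The lithium enolate of 1 (LDA, THF, −78 °C) adds to its β-carbon, so that C5'–C6' is formed instead of C1'–C6'. Protonation gives the open-chain compound 7, where the fallback comes back to the route; here 7 is isolated. KOC(CH3)3 in (CH3)3COH then has only the Claisen closure C3'–C4' left to perform and gives 8.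

**Risk 2, step 6** (together with the facial selectivity of step 5). Three processes could interfere:
- The C5' benzyloxy group lies on the face from which selenium must arrive. Poor facial selectivity would place selenium trans to C6'–H, where the selenoxide has no syn hydrogen to remove.
- Nucleophilic loss of selenium from the α-seleno β-dicarbonyl unit would return the unoxidised ring.
- Selenium by-products could over-oxidise the electron-rich arene.

The fallback aromatises first and formylates the arene afterwards. It sets out from 8 and comes back at 13.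
- Double deprotonation and O-silylation (LiN(SiMe3)2, 2.2 equiv, Me3SiCl, THF, −78 → 0 °C) gives tert-butyl trans-5-(benzyloxy)-6-methyl-2,4-bis[(trimethylsilyl)oxy]cyclohexa-1,3-diene-1-carboxylate F2.
- DDQ (CH2Cl2, 0 °C) dehydrogenates this cyclohexa-1,3-diene without any stereochemical requirement. It gives tert-butyl 5-(benzyloxy)-6-methyl-2,4-bis[(trimethylsilyl)oxy]benzoate F3, whose capped phenols resist further oxidation.
- K2CO3 in MeOH removes the silyl groups and gives tert-butyl 5-(benzyloxy)-2,4-dihydroxy-6-methylbenzoate F4.
- Magnesium-mediated ortho-formylation (MgCl2, Et3N, (CH2O)n, MeCN, reflux) at C3', the only free ring position, gives 13.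

**Risk 3, step 12.** Coupling between two di-ortho-substituted partners may be slow, and the activated acid could then rearrange by O→N acyl shift. Acylation might also occur at more than one hydroxyl, and the hydroxyhydroquinone unit of 14 is prone to air oxidation.

The fallback changes the protecting-group plan so that ring B offers a single hydroxyl and is never a free triol. It sets out from 13 and comes back at 21.
- NaH and MOMCl (DMF, 0 °C) give tert-butyl 5-(benzyloxy)-3-formyl-2,4-bis(methoxymethoxy)-6-methylbenzoate F5.
- Hydrogenolysis (H2, Pd/C, EtOAc) gives tert-butyl 3-formyl-5-hydroxy-2,4-bis(methoxymethoxy)-6-methylbenzoate F6.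
- Esterification with 19 (DCC, DMAP, CH2Cl2) gives tert-butyl 3-formyl-5-[(3-formyl-2-hydroxy-4-methoxy-6-methylbenzoyl)oxy]-2,4-bis(methoxymethoxy)-6-methylbenzoate F7.
- CF3CO2H in moist CH2Cl2 removes both acetals and the tert-butyl ester in one operation to give 21.

## Further compounds

F1 | step 3 | tert-butyl 2-ethylidene-3-oxobutanoate (E/Z mixture) | CC=C(C(C)=O)C(=O)OC(C)(C)C
F2 | step 6 | tert-butyl trans-5-(benzyloxy)-6-methyl-2,4-bis[(trimethylsilyl)oxy]cyclohexa-1,3-diene-1-carboxylate (racemic) | CC(C)(C)OC(=O)C1=C(O[Si](C)(C)C)C=C(O[Si](C)(C)C)[C@@H](OCc2ccccc2)[C@@H]1C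
F3 | step 6 | tert-butyl 5-(benzyloxy)-6-methyl-2,4-bis[(trimethylsilyl)oxy]benzoate | CC(C)(C)OC(=O)c1c(C)c(OCc2ccccc2)c(O[Si](C)(C)C)cc1O[Si](C)(C)C
F4 | step 6 | tert-butyl 5-(benzyloxy)-2,4-dihydroxy-6-methylbenzoate | CC(C)(C)OC(=O)c1c(C)c(OCc2ccccc2)c(O)cc1O
F5 | step 12 | tert-butyl 5-(benzyloxy)-3-formyl-2,4-bis(methoxymethoxy)-6-methylbenzoate | CC(C)(C)OC(=O)c1c(C)c(OCc2ccccc2)c(OCOC)c(C=O)c1OCOC
F6 | step 12 | tert-butyl 3-formyl-5-hydroxy-2,4-bis(methoxymethoxy)-6-methylbenzoate | CC(C)(C)OC(=O)c1c(C)c(O)c(OCOC)c(C=O)c1OCOC
F7 | step 12 | tert-butyl 3-formyl-5-[(3-formyl-2-hydroxy-4-methoxy-6-methylbenzoyl)oxy]-2,4-bis(methoxymethoxy)-6-methylbenzoate | COc1cc(C)c(C(=O)Oc2c(C)c(C(=O)OC(C)(C)C)c(OCOC)c(C=O)c2OCOC)c(O)c1C=O
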